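(The earlier runs and the new flask come from a simulation for substances that don't exist.)

Two questions stand on Friday's flask, and its curve answers both.

common to all: starting material 20 mM (in portions, 4)
- Friday's: reagent 60 mM; the very flask that is asked about, followed so far; portions every 25 s
- Thursday's: reagent 90 mM; run made earlier; portions every 25 s
- flask: reagent 60.0 mM; the portions of starting material follow each other after 25 s, the first at the start; time 10 min

| run | time / min | side product / % | triple product / % | bis adduct / % | mono adduct / % | starting material / % |
|---|---|---|---|---|---|---|
| Friday's | 0.250 | 0 | 1.2 | 5.7 | 4.9 | 10.5 |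
| Friday's | 0.333 | 0 | 1.8 | 5.9 | 4.6 | 7.9 |
| Friday's | 0.500 | 0.6 | 4.6 | 8.0 | 7.1 | 23.9 |
| Friday's | 0.833 | 0.1 | 10.8 | 13.0 | 6.5 | 10.5 |
| Friday's | 1.33 | 0.2 | 21.2 | 20.4 | 11.2 | 34.6 |
| Friday's | 2.00 | 0.7 | 31.0 | 26.1 | 10.8 | 18.3 |
| Friday's | 3.00 | 0.7 | 44.7 | 23.6 | 6.8 | 13.3 |
| Thursday's | 0.417 | 0.5 | 9.6 | 7.4 | 3.3 | 4.3 |
| Thursday's | 1.00 | 0.2 | 25.4 | 14.0 | 7.5 | 18.1 |
| Thursday's | 2.00 | 0.7 | 54.0 | 20.0 | 7.1 | 11.3 |
| Thursday's | 3.00 | 1.8 | 72.0 | 11.8 | 3.0 | 7.6 |
| Thursday's | 4.00 | 1.9 | 82.7 | 8.1 | 1.8 | 4.2 |
| Thursday's | 6.00 | 1.7 | 92.4 | 2.2 | 1.6 | 1.7 |
| Thursday's | 8.00 | 1.6 | 96.3 | 1.1 | 0.5 | 1.0 |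

(standard deviation of a reading: 0.5 percentage points)

* the species that holds most of what was charged as starting material, at 10 min (mono adduct / triple product / starting material / side product / bis adduct)
* the largest share itself, whichever of these holds it, in percent of the starting material charged

- a reading or a percentage of bis adduct counts all its forms, free or not
- a reading at the moment of an addition is taken just before it
- a reading or a percentage of starting material is of its free form alone
- percentages count the whole charge, also what has not yet gone in

In Friday's flask, triple product gains 26 percentage points in the 1.50 min from 0.500 min. The last portion goes in at 1.25 min, and triple product and bis adduct read level at 1.33 min, 21.2% against 20.4%, which is within the scatter. Then comes the knee: the 1.00 min from 2.00 min adds 14 points.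

What matters from here is the unfinished share, the part of the charge that is neither triple product nor side product: 68.3% at 2.00 min and 54.6% at 3.00 min. Friday's charge holds 60 mM of reagent on 20 mM of starting material, a ratio of 3.00, which is what triple product takes. So [reagent] shrinks with the unfinished share, and the tail should run second-order: each halving takes twice as long as the one before.

We call the tail time, the time the unfinished share needs to halve from its value at 3.00 min, 4.99 min; it is a reading from two rows and carries their scatter. Over the time left, it brings the unfinished share to 22.7%. Taking off Thursday's side product reading of 1.9% at 4.00 min as a stand-in for Friday's flask, we expect triple product at 75.4%, above the forecast.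

The forecast says triple product at 73%, between 66% and 79%: “This gives a second-order tail”.

Friday's flask gives triple product at 76.4%, so the forecast stands, and the unfinished share is 20.6%, a little below our 22.7%.

reagent + mono adduct → bis adduct + by-product (k = 110 /M/min); starting material + reagent → mono adduct + by-product (k = 49.0 /M/min); mono adduct → side product (k = 0.0570 /min); reagent + bis adduct → triple product + by-product (k = 90.0 /M/min); starting material + bis adduct ⇌ idle adduct A, settled at all times (K = 370 /M); reagent + by-product ⇌ idle adduct B, settled at all times (K = 46.0 /M) The same flask read at 40.0 min shows 3.46% unfinished, where the tail time gives 6.48%. The flask has not come to rest at 10.0 min. At 100 min triple product stands at 93.9%, 17 points higher, and side product at 5.77%.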